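**Assumption:** briarane numbering (C1–C20) is used for all intermediates; (S)-Roche ester, (R)-4-hydroxycyclopent-2-en-1-one, 5-bromopent-2-yne and the two Grignard reagents are taken as purchasable. The chiral ligand enantiomers in steps 13 and 18 would be assigned by a short screen.

## Retrosynthetic overview

1. Target ⇐ macrocyclic 6-hydroxy-5(16)-ene by SN2 chlorination, C12 oxidation/α-methylenation/reduction, hydroxyl-directed 11,20-epoxidation and final acetylation; the ten-membered ring is closed last (C5–C6, Nozaki–Hiyama–Kishi).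
2. Ring A with the C1 quaternary centre and the C2 carbinol ⇐ epoxidation/semipinacol ring expansion of a 1-alkenylcyclopentanol (1,2-shift of C10 from C14 to C1): the key step.
3. Cyclopentanol ⇐ alkenylcerium (C15, C1–C5, C16) + cyclopentanone; C9–C10 by anti boron aldol of an (S)-4-silyloxycyclopentanone enolate with a lactone aldehyde.
4. Lactone aldehyde (C6–C9, C17–C19) ⇐ group- and face-selective iodolactonisation of a divinyl carbinol acid from (S)-Roche ester.
5. Ring order: γ-lactone first (own fragment), purchased cyclopentane expanded to six-membered ring A, ten-membered ring third, spiro-epoxide last.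

## Route

Step 1
Reactants: 1 methyl (S)-3-hydroxy-2-methylpropanoate
Product: 2 (S)-2-methyl-3-vinylpent-4-ene-1,3-diol
Conditions: vinylmagnesium bromide (4.5 equiv), CeCl3, THF, −78 → 0 °C
Reagents that add atoms: vinylmagnesium bromide, C=C[Mg]Br
Why: Double Grignard 1,2-addition to the ester (CeCl3 suppresses enolisation and conjugate addition to the intermediate vinyl ketone) gives the divinyl carbinol, with C17 taken from the chiral pool.

Step 2
Reactants: 2 (S)-2-methyl-3-vinylpent-4-ene-1,3-diol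
Product: 3 (R)-3-hydroxy-2-methyl-3-vinylpent-4-enoic acid
Conditions: TEMPO (20 mol%), PhI(OAc)2 (2.2 equiv), MeCN/H2O 1:1, 0 °C → rt
Reagents that add atoms: water, O
Why: Nitroxyl-catalysed oxidation of the primary alcohol to the acid; the tertiary alcohol cannot be oxidised and the near-neutral medium preserves the α-stereocentre.

Step 3
Reactants: 3 (R)-3-hydroxy-2-methyl-3-vinylpent-4-enoic acid
Product: 4 (3R,4S,5R)-4-hydroxy-5-(iodomethyl)-3-methyl-4-vinyldihydrofuran-2(3H)-one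
Conditions: I2 (3 equiv), NaHCO3, MeCN/H2O, 0 °C, dark
Reagents that add atoms: iodine, II
Why: Kinetic 5-exo iodolactonisation in which the allylic hydroxyl places the iodomethyl group cis to itself and the vinyl group trans to the C17 methyl is the one left behind, setting C7 and C8 relative to C17.

Step 4
Reactants: 4 (3R,4S,5R)-4-hydroxy-5-(iodomethyl)-3-methyl-4-vinyldihydrofuran-2(3H)-one
Product: 5 (3R,4S,5R)-5-(iodomethyl)-3-methyl-4-(triethylsilyloxy)-4-vinyldihydrofuran-2(3H)-one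
Conditions: Et3SiOTf, 2,6-lutidine, CH2Cl2, −78 → 0 °C
Reagents that add atoms: triethylsilyl triflate, CC[Si](CC)(CC)OS(=O)(=O)C(F)(F)F
Why: Silyl triflate silylation of the tertiary alcohol, so that the later aldehyde can meet an enolate.

Step 5
Reactants: 5 (3R,4S,5R)-5-(iodomethyl)-3-methyl-4-(triethylsilyloxy)-4-vinyldihydrofuran-2(3H)-one
Product: 7 (2R,3S,4R)-2-(iodomethyl)-4-methyl-5-oxo-3-(triethylsilyloxy)tetrahydrofuran-3-carbaldehyde, via ozonide 6 (not isolated)
Conditions: O3, CH2Cl2, −78 °C; then PPh3, −78 °C → rt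
Reagents that add atoms: ozone, [O-][O+]=O
Why: Ozonolysis with reductive work-up turns the remaining vinyl group into the non-enolisable C9 aldehyde without touching a stereocentre.

Step 6
Reactants: 8 (R)-4-hydroxycyclopent-2-en-1-one
Product: 9 (R)-4-(triethylsilyloxy)cyclopent-2-en-1-one
Conditions: Et3SiCl, imidazole, CH2Cl2, 0 °C
Reagents that add atoms: chlorotriethylsilane, CC[Si](Cl)(CC)CC
Why: Base-mild silylation of the secondary alcohol; the C12 stereocentre is the one kept in the target.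

Step 7
Reactants: 9 (R)-4-(triethylsilyloxy)cyclopent-2-en-1-one
Product: 10 triethyl{[(4S)-4-(triethylsilyloxy)cyclopent-1-en-1-yl]oxy}silane
Conditions: Et3SiH, RhCl(PPh3)3 (1 mol%), THF, 50 °C
Reagents that add atoms: triethylsilane, CC[SiH](CC)CC
Why: Rhodium-catalysed 1,4-hydrosilylation of the enone gives the regiodefined C14=C10 enol silane, away from the silyloxy-bearing side.

Step 8
Reactants: 10 triethyl{[(4S)-4-(triethylsilyloxy)cyclopent-1-en-1-yl]oxy}silane; 7 (2R,3S,4R)-2-(iodomethyl)-4-methyl-5-oxo-3-(triethylsilyloxy)tetrahydrofuran-3-carbaldehyde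
Product: 13 anti-aldol adduct (C14 cyclopentanone; 9-OH; 8-OTES; 12-OTES), via lithium enolate 11 (not isolated), via boron enolate 12 (not isolated)
Conditions: MeLi, THF, 0 °C; (c-C6H11)2BCl, −78 °C; then 7, −78 → −20 °C; H2O2, pH 7 buffer, MeOH, 0 °C
Reagents that add atoms: none
Why: Zimmerman–Traxler boron aldol of the cyclic (E)-enolate gives the anti adduct, and attack on the enolate face opposite the 12-silyloxy group (2,4-trans) fixes C10 and with it C9.

Step 9
Reactants: 13 anti-aldol adduct (C14 cyclopentanone; 9-OH; 8-OTES; 12-OTES)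
Product: 14 silyl-protected aldol (C14 cyclopentanone; 9-OTBS; 8-OTES; 12-OTES)
Conditions: t-BuMe2SiOTf, 2,6-lutidine, CH2Cl2, −78 → 0 °C
Reagents that add atoms: tert-butyldimethylsilyl triflate, CC(C)(C)[Si](C)(C)OS(=O)(=O)C(F)(F)F
Why: Silyl triflate protection of the hindered β-hydroxyl without retro-aldol or elimination, so that it cannot open the later epoxide.

Step 10
Reactants: 15 5-bromopent-2-yne
Product: 17 (E)-5-bromo-2-iodopent-2-ene, via alkenylzirconocene chloride 16 (not isolated)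
Conditions: Cp2Zr(H)Cl (2 equiv), THF, 45 °C; then I2, 0 °C
Reagents that add atoms: iodine, II
Why: syn-Hydrozirconation equilibrates to zirconium on the less hindered methyl-bearing carbon and iodinolysis with retention gives the (E)-2-iodo-2-alkene.

Step 11
Reactants: 17 (E)-5-bromo-2-iodopent-2-ene
Product: 18 (E)-(6-iodohepta-1,5-dien-2-yl)trimethylsilane
Conditions: (1-(trimethylsilyl)vinyl)magnesium bromide, Li2CuCl4 (3 mol%), THF, −20 → 0 °C
Reagents that add atoms: (1-(trimethylsilyl)vinyl)magnesium bromide, C=C([Mg]Br)[Si](C)(C)C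
Why: Copper-catalysed (Kochi) Grignard coupling at the primary bromide forms C4–C5; the alkenyl iodide is inert at this temperature.

Step 12
Reactants: 18 (E)-(6-iodohepta-1,5-dien-2-yl)trimethylsilane; 14 silyl-protected aldol (C14 cyclopentanone; 9-OTBS; 8-OTES; 12-OTES)
Product: 21 tertiary allylic cyclopentanol (C14-OH; E-C1=C2; C5 vinylsilane), via alkenyllithium 19 (not isolated), via alkenylcerium dichloride 20 (not isolated)
Conditions: t-BuLi (2.05 equiv), Et2O, −78 °C; CeCl3, THF, −78 °C; then 14, −78 °C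
Reagents that add atoms: none
Why: Iodine–lithium exchange with retention, then 1,2-addition of the weakly basic organocerium to the ketone in preference to the lactone, anti to the C10 side chain; the C14 configuration is lost later.

Step 13
Reactants: 21 tertiary allylic cyclopentanol (C14-OH; E-C1=C2; C5 vinylsilane)
Product: 24 ring A cyclohexanone (14-oxo; 2-OAc; C1 quaternary), via epoxy alcohol 22 (not isolated), via hydroxy ketone 23 (not isolated)
Conditions: Hf(Ot-Bu)4 (10 mol%), trans-cyclohexane-1,2-diamine-derived bis-hydroxamic acid ligand (12 mol%) of the handedness that delivers 22, cumene hydroperoxide (1.5 equiv), toluene, 0 °C; then Hf(OTf)4 (15 mol%), CH2Cl2, −40 → −10 °C; then Ac2O, pyridine, DMAP, 0 °C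
Reagents that add atoms: cumene hydroperoxide, CC(C)(OO)c1ccccc1; acetic anhydride, CC(=O)OC(C)=O
Why: Proposed new method: a one-flask, ligand-controlled oxygenative semipinacol ring expansion. The chiral tetravalent-hafnium bis-hydroxamate, bound to the tertiary alkoxide, first delivers oxygen to C1=C2 to give the (1R,2S)-epoxy alcohol; the ligand decides the face because the substrate's own A(1,2) bias between its two sp3 ring arms is weak. Added Hf(OTf)4 then ionises the epoxide at tertiary C1 while the antiperiplanar C10–C14 bond migrates (retention at C10, inversion at C1), turning the cyclopentanol into ring A with the C1 quaternary centre and the C2 carbinol, which is acetylated before retro-aldol can occur. The closest known reactions are the hafnium/bis-hydroxamic acid epoxidation of tertiary allylic alcohols and the Lewis-acid semipinacol rearrangement of 2,3-epoxy alcohols; they have not been merged nor applied to a cyclopentanol-to-cyclohexanone expansion with an oxygenated secondary migrating carbon.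

Step 14
Reactants: 24 ring A cyclohexanone (14-oxo; 2-OAc; C1 quaternary)
Product: 27 13-(4-methylpentanoyloxy) ketone (14-oxo; 2-OAc), via sodium enolate 25 (not isolated), via sodium alkoxide 26 (not isolated)
Conditions: NaN(SiMe3)2, THF, −78 °C; 2-(phenylsulfonyl)-3-phenyloxaziridine, −78 °C; then 4-methylpentanoyl chloride, DMAP, −78 → 0 °C
Reagents that add atoms: 2-(phenylsulfonyl)-3-phenyloxaziridine, O=S(=O)(c1ccccc1)N1OC1c1ccccc1; 4-methylpentanoyl chloride, CC(C)CCC(Cl)=O
Why: Only C13 can enolise, so Davis enolate hydroxylation and in-situ O-acylation install the ester there, on the face away from the axial C15 methyl, which is also the thermodynamically preferred equatorial position.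

Step 15
Reactants: 27 13-(4-methylpentanoyloxy) ketone (14-oxo; 2-OAc)
Product: 29 2,14-diacetate (13-ester; 12-OTES; C5 vinylsilane; C6 iodide), via lithium alkoxide 28 (not isolated)
Conditions: LiBH(s-Bu)3, THF, −78 °C; then Ac2O, DMAP, −78 → −20 °C
Reagents that add atoms: acetic anhydride, CC(=O)OC(C)=O
Why: The bulky hydride attacks equatorially because the axial path is blocked by the axial 12-silyloxy group, giving the axial C14 alkoxide cis to the 13-ester, which is acetylated cold before acyl migration.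

Step 16
Reactants: 29 2,14-diacetate (13-ester; 12-OTES; C5 vinylsilane; C6 iodide)
Product: 30 vinyl iodide (C5 iodoalkene; C6 iodide)
Conditions: N-iodosuccinimide, MeCN/ClCH2CN 4:1, 0 °C
Reagents that add atoms: N-iodosuccinimide, O=C1CCC(=O)N1I
Why: ipso-Iododesilylation of the 1,1-disubstituted vinylsilane through the β-silyl cation keeps the alkene in place.

Step 17
Reactants: 30 vinyl iodide (C5 iodoalkene; C6 iodide)
Product: 31 seco-aldehyde (C6 aldehyde; C5 iodoalkene)
Conditions: Me3NO (anhydrous, 5 equiv), DMSO, rt → 40 °C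
Reagents that add atoms: trimethylamine N-oxide, C[N+](C)(C)[O-]
Why: Kornblum-type N-oxide oxidation of the primary iodide to the aldehyde under nearly neutral conditions; the alkenyl iodide does not react.

Step 18
Reactants: 31 seco-aldehyde (C6 aldehyde; C5 iodoalkene)
Product: 32 macrocyclic (6R)-allylic alcohol (ten-membered ring closed; 5(16)-ene)
Conditions: CrCl2 (8 equiv), NiCl2 (2 mol%), Kishi-type oxazoline–sulfonamide ligand (8.8 equiv) of the enantiomeric series that gives 6R, Et3N, THF, rt, 2 mM, slow addition of 31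
Reagents that add atoms: none
Why: Intramolecular Nozaki–Hiyama–Kishi coupling forms C5–C6 and the ten-membered ring, helped by the trans-disposed arms on ring A and on the lactone, with the C6 carbinol set by the chiral ligand.

Step 19
Reactants: 32 macrocyclic (6R)-allylic alcohol (ten-membered ring closed; 5(16)-ene)
Product: 33 macrocyclic (6S)-allylic chloride
Conditions: PPh3, Cl3CC(O)CCl3, 2,6-di-tert-butylpyridine, CH2Cl2, −20 → 0 °C
Reagents that add atoms: hexachloroacetone, ClC(Cl)(Cl)C(=O)C(Cl)(Cl)Cl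
Why: Phosphine/hexachloroacetone deoxychlorination of the secondary allylic alcohol proceeds by SN2 with inversion and without allylic transposition, giving the C6 chloride of the target.

Step 20
Reactants: 33 macrocyclic (6S)-allylic chloride
Product: 35 C12 ketone (8-OTES and 9-OTBS kept), via C12 alcohol 34 (not isolated)
Conditions: IBX (4 equiv), DMSO, rt
Reagents that add atoms: none
Why: IBX in DMSO cleaves the secondary triethylsilyl ether in preference to the TBS and tertiary TES ethers and oxidises the freed alcohol to the ketone in the same flask.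

Step 21
Reactants: 35 C12 ketone (8-OTES and 9-OTBS kept)
Product: 39 exo-methylene ketone (12-oxo; 11(20)-ene), via lithium enolate 36 (not isolated), via Mannich base 37 (not isolated), via ammonium iodide 38 (not isolated)
Conditions: LiN(SiMe3)2 (1.05 equiv), THF, −78 °C; Me2N=CH2+ I−, −78 → 0 °C; then MeI, CH2Cl2, rt; aq. NaHCO3
Reagents that add atoms: Eschenmoser's salt, C=[N+](C)C.[I-]
Why: Kinetic deprotonation at the less hindered C11 methylene (avoiding the C13 enolate that could expel the 14-acetate), Mannich reaction and Hofmann-type elimination give the α-methylene ketone.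

Step 22
Reactants: 39 exo-methylene ketone (12-oxo; 11(20)-ene)
Product: 40 allylic alcohol (axial 12-OH cis to the 13- and 14-esters)
Conditions: NaBH4, CeCl3·7H2O, MeOH/THF, −78 °C
Reagents that add atoms: none
Why: Luche 1,2-reduction in which hydride enters equatorially, the axial trajectory being shielded by the axial 14-acetate, so the C12 hydroxyl is axial as in the target.

Step 23
Reactants: 40 allylic alcohol (axial 12-OH cis to the 13- and 14-esters)
Product: 41 triol (8-OH; 9-OH; 12-OH)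
Conditions: HF (48% aq.), MeCN, 0 °C → rt
Reagents that add atoms: none
Why: Acidic fluoride desilylation removes the secondary TBS and tertiary TES ethers without base-induced acyl migration and before the acid-sensitive epoxide exists.

Step 24
Reactants: 41 triol (8-OH; 9-OH; 12-OH)
Product: 42 11,20-epoxy triol
Conditions: VO(acac)2 (5 mol%), t-BuOOH (1.2 equiv), CH2Cl2, 0 °C
Reagents that add atoms: tert-butyl hydroperoxide, CC(C)(C)OO
Why: Vanadium-catalysed hydroxyl-directed epoxidation delivers oxygen to C11=C20 syn to the axial 12-OH, which sits over that π-face; the C5=C16 alkene has no directing hydroxyl and is deactivated by the allylic chloride.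

Step 25
Reactants: 42 11,20-epoxy triol
Product: 43 CNP0196150.1 (target)
Conditions: Ac2O, DMAP (cat.), pyridine, CH2Cl2, 0 °C → rt
Reagents that add atoms: acetic anhydride, CC(=O)OC(C)=O
Why: DMAP-catalysed acetylation of the two secondary hydroxyls at C9 and C12; the tertiary 8-OH does not react.

## Compound list

1 | methyl (S)-3-hydroxy-2-methylpropanoate ((S)-Roche ester) | COC(=O)[C@@H](C)CO | starting material
2 | (S)-2-methyl-3-vinylpent-4-ene-1,3-diol | C=CC(O)(C=C)[C@@H](C)CO | intermediate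
3 | (R)-3-hydroxy-2-methyl-3-vinylpent-4-enoic acid | C=CC(O)(C=C)[C@@H](C)C(=O)O | intermediate
4 | (3R,4S,5R)-4-hydroxy-5-(iodomethyl)-3-methyl-4-vinyldihydrofuran-2(3H)-one (OH, CH2I and CH3 on one face) | C=C[C@]1(O)[C@@H](C)C(=O)O[C@H]1CI | intermediate
5 | (3R,4S,5R)-5-(iodomethyl)-3-methyl-4-(triethylsilyloxy)-4-vinyldihydrofuran-2(3H)-one | C=C[C@]1(O[Si](CC)(CC)CC)[C@@H](C)C(=O)O[C@H]1CI | intermediate
6 | ozonide of 5 (3-lactonyl-1,2,4-trioxolane, both epimers at the trioxolane carbon; not isolated) | C1OOC(O1)[C@]1(O[Si](CC)(CC)CC)[C@@H](C)C(=O)O[C@H]1CI | intermediate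
7 | (2R,3S,4R)-2-(iodomethyl)-4-methyl-5-oxo-3-(triethylsilyloxy)tetrahydrofuran-3-carbaldehyde | O=C[C@]1(O[Si](CC)(CC)CC)[C@@H](C)C(=O)O[C@H]1CI | intermediate
8 | (R)-4-hydroxycyclopent-2-en-1-one | O=C1C[C@@H](O)C=C1 | starting material
9 | (R)-4-(triethylsilyloxy)cyclopent-2-en-1-one | O=C1C[C@@H](O[Si](CC)(CC)CC)C=C1 | intermediate
10 | triethyl{[(4S)-4-(triethylsilyloxy)cyclopent-1-en-1-yl]oxy}silane | CC[Si](CC)(CC)OC1=CC[C@H](O[Si](CC)(CC)CC)C1 | intermediate
11 | lithium (S)-4-(triethylsilyloxy)cyclopent-1-en-1-olate (not isolated) | [Li]OC1=CC[C@H](O[Si](CC)(CC)CC)C1 | intermediate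
12 | dicyclohexylboron enolate of the same ketone (not isolated) | C1CCCCC1B(OC1=CC[C@H](O[Si](CC)(CC)CC)C1)C1CCCCC1 | intermediate
13 | anti-aldol adduct: cyclopentanone (C14=O) with 12-OTES and, at C10, the CH(OH) (C9) group bound to C8 of the lactone; C7, C8, C9, C10, C12, C17 as in the target | O=C1C[C@@H](O[Si](CC)(CC)CC)C[C@@H]1[C@H](O)[C@]1(O[Si](CC)(CC)CC)[C@@H](C)C(=O)O[C@H]1CI | intermediate
14 | 9-O-TBS ether of 13 | O=C1C[C@@H](O[Si](CC)(CC)CC)C[C@@H]1[C@H](O[Si](C)(C)C(C)(C)C)[C@]1(O[Si](CC)(CC)CC)[C@@H](C)C(=O)O[C@H]1CI | intermediate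
15 | 5-bromopent-2-yne | CC#CCCBr | starting material
16 | (E)-(5-bromopent-2-en-2-yl)zirconocene chloride (not isolated) | C/C(=C\CCBr)[Zr](Cl)(C1C=CC=C1)C1C=CC=C1 | intermediate
17 | (E)-5-bromo-2-iodopent-2-ene | C/C(I)=C\CCBr | intermediate
18 | (E)-(6-iodohepta-1,5-dien-2-yl)trimethylsilane | C/C(I)=C\CCC(=C)[Si](C)(C)C | intermediate
19 | (E)-alkenyllithium from 18 (not isolated) | C/C([Li])=C\CCC(=C)[Si](C)(C)C | intermediate
20 | (E)-alkenylcerium dichloride from 19 (not isolated) | C/C([Ce](Cl)Cl)=C\CCC(=C)[Si](C)(C)C | intermediate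
21 | tertiary allylic cyclopentanol: C14(OH) bearing the (E)-C1(CH3)=C2H–C3H2–C4H2–C5(SiMe3)=CH2 chain trans to the C10 side chain; rest as 14 | C=C([Si](C)(C)C)CC/C=C(\C)[C@@]1(O)C[C@@H](O[Si](CC)(CC)CC)C[C@@H]1[C@H](O[Si](C)(C)C(C)(C)C)[C@]1(O[Si](CC)(CC)CC)[C@@H](C)C(=O)O[C@H]1CI | intermediate
22 | (1R,2S)-1,2-epoxy alcohol of 21 (not isolated) | C=C([Si](C)(C)C)CC[C@@H]1O[C@@]1(C)[C@@]1(O)C[C@@H](O[Si](CC)(CC)CC)C[C@@H]1[C@H](O[Si](C)(C)C(C)(C)C)[C@]1(O[Si](CC)(CC)CC)[C@@H](C)C(=O)O[C@H]1CI | intermediate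
23 | ring A hydroxy ketone: cyclohexanone (C14=O) with quaternary C1 (CH3), 2-OH, 12-OTES; C1, C2, C10 as in the target (not isolated) | C=C([Si](C)(C)C)CC[C@H](O)[C@@]1(C)C(=O)C[C@@H](O[Si](CC)(CC)CC)C[C@@H]1[C@H](O[Si](C)(C)C(C)(C)C)[C@]1(O[Si](CC)(CC)CC)[C@@H](C)C(=O)O[C@H]1CI | intermediate
24 | 2-O-acetate of 23 | C=C([Si](C)(C)C)CC[C@H](OC(C)=O)[C@@]1(C)C(=O)C[C@@H](O[Si](CC)(CC)CC)C[C@@H]1[C@H](O[Si](C)(C)C(C)(C)C)[C@]1(O[Si](CC)(CC)CC)[C@@H](C)C(=O)O[C@H]1CI | intermediate
25 | sodium C13=C14 enolate of 24 (not isolated) | C=C([Si](C)(C)C)CC[C@H](OC(C)=O)[C@@]1(C)C(O[Na])=C[C@@H](O[Si](CC)(CC)CC)C[C@@H]1[C@H](O[Si](C)(C)C(C)(C)C)[C@]1(O[Si](CC)(CC)CC)[C@@H](C)C(=O)O[C@H]1CI | intermediate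
26 | sodium alkoxide of the 13-hydroxy-14-ketone (not isolated) | C=C([Si](C)(C)C)CC[C@H](OC(C)=O)[C@@]1(C)C(=O)[C@@H](O[Na])[C@@H](O[Si](CC)(CC)CC)C[C@@H]1[C@H](O[Si](C)(C)C(C)(C)C)[C@]1(O[Si](CC)(CC)CC)[C@@H](C)C(=O)O[C@H]1CI | intermediate
27 | 13-(4-methylpentanoyloxy)-14-ketone, C13 as in the target | C=C([Si](C)(C)C)CC[C@H](OC(C)=O)[C@@]1(C)C(=O)[C@@H](OC(=O)CCC(C)C)[C@@H](O[Si](CC)(CC)CC)C[C@@H]1[C@H](O[Si](C)(C)C(C)(C)C)[C@]1(O[Si](CC)(CC)CC)[C@@H](C)C(=O)O[C@H]1CI | intermediate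
28 | lithium C14 alkoxide from 27 (not isolated) | C=C([Si](C)(C)C)CC[C@H](OC(C)=O)[C@@]1(C)[C@@H](O[Li])[C@@H](OC(=O)CCC(C)C)[C@@H](O[Si](CC)(CC)CC)C[C@@H]1[C@H](O[Si](C)(C)C(C)(C)C)[C@]1(O[Si](CC)(CC)CC)[C@@H](C)C(=O)O[C@H]1CI | intermediate
29 | 2,14-diacetate with 13-ester, 12-OTES, 9-OTBS, 8-OTES, C5 vinylsilane, C6 iodide; C14 as in the target | C=C([Si](C)(C)C)CC[C@H](OC(C)=O)[C@@]1(C)[C@@H](OC(C)=O)[C@@H](OC(=O)CCC(C)C)[C@@H](O[Si](CC)(CC)CC)C[C@@H]1[C@H](O[Si](C)(C)C(C)(C)C)[C@]1(O[Si](CC)(CC)CC)[C@@H](C)C(=O)O[C@H]1CI | intermediate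
30 | as 29 with C5(I)=CH2 in place of the vinylsilane | C=C(I)CC[C@H](OC(C)=O)[C@@]1(C)[C@@H](OC(C)=O)[C@@H](OC(=O)CCC(C)C)[C@@H](O[Si](CC)(CC)CC)C[C@@H]1[C@H](O[Si](C)(C)C(C)(C)C)[C@]1(O[Si](CC)(CC)CC)[C@@H](C)C(=O)O[C@H]1CI | intermediate
31 | as 30 with a C6 aldehyde in place of CH2I | C=C(I)CC[C@H](OC(C)=O)[C@@]1(C)[C@@H](OC(C)=O)[C@@H](OC(=O)CCC(C)C)[C@@H](O[Si](CC)(CC)CC)C[C@@H]1[C@H](O[Si](C)(C)C(C)(C)C)[C@]1(O[Si](CC)(CC)CC)[C@@H](C)C(=O)O[C@H]1C=O | intermediate
32 | macrocyclic (6R)-allylic alcohol: briarane skeleton with 5(16)-ene, 6-OH, 12-OTES, 9-OTBS, 8-OTES, 2,14-di-OAc, 13-ester | C=C1CC[C@H](OC(C)=O)[C@@]2(C)[C@@H](OC(C)=O)[C@@H](OC(=O)CCC(C)C)[C@@H](O[Si](CC)(CC)CC)C[C@@H]2[C@H](O[Si](C)(C)C(C)(C)C)[C@]2(O[Si](CC)(CC)CC)[C@@H](C)C(=O)O[C@H]2[C@@H]1O | intermediate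
33 | (6S)-chloride from 32, C6 as in the target | C=C1CC[C@H](OC(C)=O)[C@@]2(C)[C@@H](OC(C)=O)[C@@H](OC(=O)CCC(C)C)[C@@H](O[Si](CC)(CC)CC)C[C@@H]2[C@H](O[Si](C)(C)C(C)(C)C)[C@]2(O[Si](CC)(CC)CC)[C@@H](C)C(=O)O[C@H]2[C@H]1Cl | intermediate
34 | 12-alcohol from 33 (not isolated) | C=C1CC[C@H](OC(C)=O)[C@@]2(C)[C@@H](OC(C)=O)[C@@H](OC(=O)CCC(C)C)[C@@H](O)C[C@@H]2[C@H](O[Si](C)(C)C(C)(C)C)[C@]2(O[Si](CC)(CC)CC)[C@@H](C)C(=O)O[C@H]2[C@H]1Cl | intermediate
35 | 12-ketone | C=C1CC[C@H](OC(C)=O)[C@@]2(C)[C@@H](OC(C)=O)[C@@H](OC(=O)CCC(C)C)C(=O)C[C@@H]2[C@H](O[Si](C)(C)C(C)(C)C)[C@]2(O[Si](CC)(CC)CC)[C@@H](C)C(=O)O[C@H]2[C@H]1Cl | intermediate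
36 | lithium C11=C12 enolate of 35 (not isolated) | C=C1CC[C@H](OC(C)=O)[C@@]2(C)[C@@H](OC(C)=O)[C@@H](OC(=O)CCC(C)C)C(O[Li])=C[C@@H]2[C@H](O[Si](C)(C)C(C)(C)C)[C@]2(O[Si](CC)(CC)CC)[C@@H](C)C(=O)O[C@H]2[C@H]1Cl | intermediate
37 | 11-(dimethylaminomethyl)-12-ketone, epimers at C11 (not isolated) | C=C1CC[C@H](OC(C)=O)[C@@]2(C)[C@@H](OC(C)=O)[C@@H](OC(=O)CCC(C)C)C(=O)C(CN(C)C)[C@@H]2[C@H](O[Si](C)(C)C(C)(C)C)[C@]2(O[Si](CC)(CC)CC)[C@@H](C)C(=O)O[C@H]2[C@H]1Cl | intermediate
38 | trimethylammonium iodide of 37 (not isolated) | C=C1CC[C@H](OC(C)=O)[C@@]2(C)[C@@H](OC(C)=O)[C@@H](OC(=O)CCC(C)C)C(=O)C(C[N+](C)(C)C)[C@@H]2[C@H](O[Si](C)(C)C(C)(C)C)[C@]2(O[Si](CC)(CC)CC)[C@@H](C)C(=O)O[C@H]2[C@H]1Cl.[I-] | intermediate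
39 | 11(20)-methylene-12-ketone | C=C1CC[C@H](OC(C)=O)[C@@]2(C)[C@@H](OC(C)=O)[C@@H](OC(=O)CCC(C)C)C(=O)C(=C)[C@@H]2[C@H](O[Si](C)(C)C(C)(C)C)[C@]2(O[Si](CC)(CC)CC)[C@@H](C)C(=O)O[C@H]2[C@H]1Cl | intermediate
40 | 12-hydroxy-11(20)-ene, C12 as in the target | C=C1CC[C@H](OC(C)=O)[C@@]2(C)[C@@H](OC(C)=O)[C@@H](OC(=O)CCC(C)C)[C@@H](O)C(=C)[C@@H]2[C@H](O[Si](C)(C)C(C)(C)C)[C@]2(O[Si](CC)(CC)CC)[C@@H](C)C(=O)O[C@H]2[C@H]1Cl | intermediate
41 | 8,9,12-triol with 11(20)-ene | C=C1CC[C@H](OC(C)=O)[C@@]2(C)[C@@H](OC(C)=O)[C@@H](OC(=O)CCC(C)C)[C@@H](O)C(=C)[C@@H]2[C@H](O)[C@]2(O)[C@@H](C)C(=O)O[C@H]2[C@H]1Cl | intermediate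
42 | 11,20-epoxy-8,9,12-triol, C11 as in the target | C=C1CC[C@H](OC(C)=O)[C@@]2(C)[C@@H](OC(C)=O)[C@@H](OC(=O)CCC(C)C)[C@@H](O)[C@]3(CO3)[C@@H]2[C@H](O)[C@]2(O)[C@@H](C)C(=O)O[C@H]2[C@H]1Cl | intermediate
43 | CNP0196150.1 | C=C1CC[C@H](OC(C)=O)[C@@]2(C)[C@@H](OC(C)=O)[C@@H](OC(=O)CCC(C)C)[C@@H](OC(C)=O)[C@]3(CO3)[C@@H]2[C@H](OC(C)=O)[C@]2(O)[C@@H](C)C(=O)O[C@H]2[C@H]1Cl | target

## Step count and risks

Total: 25 steps. Longest linear sequence: 21 steps (1–5, 8, 9, 12–25).

Steps most likely to fail: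

Step 13 (the proposed new tandem epoxidation/semipinacol ring expansion). The risks are poor control of the epoxide face, migration of C13 instead of C10, and opening of the activated epoxide by the C9 silyl ether oxygen. The fallback uses known chemistry in separate stages and sets out from 21. Shi asymmetric epoxidation (L-fructose-derived ketone catalyst, Oxone 2KHSO5·KHSO4·K2SO4, K2CO3, MeCN/dimethoxymethane/aqueous buffer, 0 °C) puts the oxygen on C1=C2 under reagent control and epoxy alcohol 22 is isolated. BF3·OEt2 in CH2Cl2 at −78 °C then effects the known Lewis-acid semipinacol rearrangement to hydroxy ketone 23, and Ac2O/pyridine/DMAP comes back to the route at 24.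

Step 18 (ten-membered ring closure by Nozaki–Hiyama–Kishi coupling, with C6 configuration depending on the ligand).

Step 8 (aldol: anti selectivity and 2,4-trans facial control with a hindered α-quaternary aldehyde). The fallback replaces the substrate-controlled metal enolate by catalyst-controlled enamine chemistry and sets out from 9. Hydrogenation (H2, Pd on carbon, EtOAc) gives (S)-3-(triethylsilyloxy)cyclopentanone F1. A direct anti-aldol with 7 catalysed by (R)-5-(pyrrolidin-2-yl)tetrazole (20 mol%, DMSO/H2O, rt) then comes back at 13.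

Further compounds
F0 | step 13 | none | none
F1 | step 8 | (S)-3-(triethylsilyloxy)cyclopentan-1-one | O=C1C[C@@H](O[Si](CC)(CC)CC)CC1
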